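I wanted to know which species led at the end of Saturday's, Thursday's and Monday's flasks, and how much of it stood there.

in all of them: starting complex 0.10 M
- north: incoming ligand 0.20 M; run made earlier
- south: incoming ligand 0.30 M; run made earlier
- Saturday's: incoming ligand 0.400 M; time 30 h
- Thursday's: incoming ligand 0.400 M; time 60 h
- Monday's: incoming ligand 0.400 M; time 120 h

| run | time / h | starting complex / % | side product / % | complex with one exchanged / % | complex with four exchanged / % | complex with two exchanged / % |
|---|---|---|---|---|---|---|
| north | 1.50 | 97 | 0 | 2 | 1 | 0 |
| north | 5.00 | 97 | 0 | 7 | 0 | 0 |
| north | 8.00 | 93 | 0 | 5 | 0 | 0 |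
| north | 12.0 | 89 | 0 | 7 | 0 | 3 |
| north | 20.0 | 84 | 0 | 7 | 0 | 4 |
| north | 25.0 | 83 | 0 | 12 | 2 | 6 |
| north | 30.0 | 81 | 2 | 11 | 0 | 4 |
| south | 2.50 | 96 | 2 | 3 | 1 | 0 |
| south | 4.00 | 95 | 0 | 4 | 1 | 1 |
| south | 6.00 | 94 | 0 | 5 | 0 | 2 |
| south | 8.00 | 88 | 0 | 6 | 0 | 0 |
| south | 12.0 | 86 | 0 | 11 | 2 | 3 |
| south | 20.0 | 81 | 3 | 10 | 1 | 6 |
| south | 30.0 | 74 | 1 | 15 | 2 | 9 |

(readings scatter by 1.5 percentage points)

1. which of these there is most of at the end, counted by the starting complex in it, Saturday's (complex with two exchanged / complex with four exchanged / side product / starting complex / complex with one exchanged)
2. which of these there is most of at the end, counted by the starting complex in it, Thursday's (complex with two exchanged / complex with four exchanged / side product / starting complex / complex with one exchanged)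
3. which of these there is most of at the end, counted by the starting complex in it, Monday's (complex with two exchanged / complex with four exchanged / side product / starting complex / complex with one exchanged)
4. final amount of the leader among these, as a percentage of the starting complex charged, in Saturday's
5. final amount of the leader among these, as a percentage of the starting complex charged, in Thursday's
6. final amount of the leader among these, as a percentage of the starting complex charged, in Monday's



1. Read as pseudo-first-order, the last starting-complex readings gave a second-order constant of 0.0351 /M/h in the north run and 0.0335 /M/h in the south run. I used their mean, 0.0343 /M/h.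

2. For the first extreme, I froze incoming ligand at its charge. The natural logarithm of two, divided by the constant and by 0.400 M, gave 50.5 h: the frozen-ligand half-life of starting complex. This version left 66.3% at 30 h, 43.9% at 60 h and 19.3% at 120 h.

3. For the second extreme, I let each lost starting complex go straight to complex with four exchanged. The charges stood at 4.00 ligand per complex, so in this version ligand fell in step with starting complex, and the loss became second order. This version left 70.8%, 54.9% and 37.8% at those times.

4. I expected the flasks between these edges, on the assumption that every step ran forward and ligand was used for nothing else. I took the midpoints: 68.5%, 49.4% and 28.5%. My call was starting complex as leader in each flask, though with little confidence on Monday's.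

5. The forecast named starting complex at 68% for Saturday's, starting complex at 49% for Thursday's and complex with two exchanged at 34% for Monday's, which differs from my Monday's call: “two-exchanged narrowly overtakes, though this call is uncertain”.

6. The flasks gave starting complex at 66.9% on Saturday's, starting complex at 55.7% on Thursday's and starting complex at 50.7% on Monday's.

    complex with two exchanged + incoming ligand ⇌ leaving ligand + complex with three exchanged (K = 0.0980, k = 0.00170 /M/min)
    starting complex + incoming ligand ⇌ leaving ligand + complex with one exchanged (K = 0.280, k = 7.50 × 10⁻⁴ /M/min)
    complex with one exchanged + incoming ligand ⇌ leaving ligand + complex with two exchanged (K = 0.200, k = 0.00480 /M/min)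
    complex with three exchanged + incoming ligand ⇌ leaving ligand + complex with four exchanged (K = 0.490, k = 0.00690 /M/min)
    2 incoming ligand → homo dimer (k = 2.50 × 10⁻⁴ /M/min)
    complex with one exchanged → side product (k = 4.70 × 10⁻⁵ /min)

7. Monday's had run 2.38 frozen-ligand half-lives, yet its starting complex stood above even the upper edge of 37.8%, and left ten times as long it still held 46.1%. For a neighbouring flask like Monday's but charged with 0.16 M of incoming ligand, the frozen-ligand half-life became 126 h, and freezing the ligand gave 51.7% at 120 h. That flask held 66.2% of starting complex.

The data were computed for an exercise; the scatter is artificial.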